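## Retrosynthetic overview
1. The target comes from its (1S)-configured (R)-1-phenylethyl pseudo-ester. C-1 is fixed by separating diastereomers, and the auxiliary is removed last by neutral hydrogenolysis.
2. The dioxepinone ring is the last ring formed. Its aryl ester C–O comes from carbodiimide lactonisation, and before that the diaryl ether C–O comes from SNAr of a ring B phenol on a ring A aryl fluoride flanked by CHO and CO2Bn.
3. The ring B phenol comes from methyl orsellinate. Side-chain dibromination and hydrolysis close the lactone ring (second ring), and bromination, borylation and oxidation install the ether oxygen.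
4. Key C–C disconnection: methyl orsellinate comes from methyl acetoacetate and methyl crotonate by intermolecular Michael addition, then Dieckmann closure and aromatisation (ring B carbocycle, first ring).
5. Ring A is bought as 3,5-difluorotoluene. CHO is added by ortho-lithiation, OMe by SNAr, and CO2Bn by bromination and carbonylation.

Assumption: the single stereocentre, (S) at lactol carbon C-1, is a pseudo-acid carbon that can epimerise through the open formyl-acid. It is therefore set at the very end, unmasked under neutral aprotic conditions, and 29 is kept cold, dry and free of acid or base.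

## Route

Step 1
Reactants: 1 methyl acetoacetate; 2 methyl (E)-but-2-enoate (methyl crotonate)
Product: 4 methyl 2-hydroxy-6-methyl-4-oxocyclohex-2-ene-1-carboxylate (methyl dihydroorsellinate; racemic), via Michael adduct 3 (not isolated)
Conditions: NaOMe (1.1 equiv), MeOH, reflux, 20 h; then aq. HCl, 0 °C
Reagents that add atoms: none
Why: The sodium enolate of 1 adds to the β-carbon of 2 in an intermolecular Michael addition (the C–C bond that joins the two fragments), the methyl-ketone enolate of 3 then closes the six-membered ring by Dieckmann (intramolecular Claisen) condensation, and the stable 1,3-dione enolate drives both equilibria; the two stereocentres of 4 are erased in step 2.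

Step 2
Reactants: 4 methyl dihydroorsellinate
Product: 6 methyl 2,4-dihydroxy-6-methylbenzoate (methyl orsellinate), via bromo-dione 5 (not isolated)
Conditions: Br2 (1.0 equiv), DMF, 0 °C; then 80 °C, 12 h
Reagents that add atoms: none
Why: One equivalent of Br2 brominates the doubly activated C-3 of the enolised 1,3-dione and heating expels HBr with tautomerisation to the resorcinol (bromination–dehydrobromination aromatisation), 80 °C being low enough to keep the ester.

Step 3
Reactants: 6 methyl orsellinate
Product: 7 methyl 2,4-diacetoxy-6-methylbenzoate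
Conditions: Ac2O (3 equiv), pyridine, DMAP (5 mol%), rt
Reagents that add atoms: acetic anhydride CC(=O)OC(C)=O
Why: DMAP-catalysed O-acylation caps both phenols, including the hydrogen-bonded 2-OH, as acetates that deactivate the ring so that step 4 attacks only the side chain.

Step 4
Reactants: 7 methyl 2,4-diacetoxy-6-methylbenzoate
Product: 9 methyl 2,4-diacetoxy-6-(dibromomethyl)benzoate, via monobromide 8 (not isolated)
Conditions: NBS (2.4 equiv), AIBN (5 mol%), PhCF3, reflux, visible light
Reagents that add atoms: N-bromosuccinimide O=C1CCC(=O)N1Br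
Why: Wohl–Ziegler radical bromination takes the only benzylic C–H bonds twice, as with methyl o-toluate, while the diacetoxy ring is too electron-poor for nuclear bromination in a non-polar solvent.

Step 5
Reactants: 9 methyl 2,4-diacetoxy-6-(dibromomethyl)benzoate
Product: 10 3,5,7-trihydroxyisobenzofuran-1(3H)-one (racemic lactol form of 2-formyl-4,6-dihydroxybenzoic acid)
Conditions: 1,4-dioxane/1 M aq. H2SO4 (1:1), 0.05 M, 85 °C, N2, 8 h
Reagents that add atoms: water O
Why: Acid hydrolysis turns the gem-dibromide into the aldehyde and cleaves both acetates, and the aldehyde hydrate attacks the neighbouring methyl ester (neighbouring-group participation) so that the lactone ring closes to the lactol, whose new C-3 centre is racemic and is only fixed in step 17.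

Step 6
Reactants: 10 3,5,7-trihydroxyisobenzofuran-1(3H)-one
Product: 11 5,7-dihydroxy-3-methoxyisobenzofuran-1(3H)-one (racemic)
Conditions: MeOH, H2SO4 (2 mol%), reflux, 3 h
Reagents that add atoms: methanol CO
Why: Acid-catalysed pseudo-esterification (Fischer-type acetalisation of the cyclic lactol through its oxocarbenium ion) masks the aldehyde/acid pair in one stroke as a 3-methoxyphthalide that tolerates the mild bases, palladium catalysis and hydrogenolysis that follow.

Step 7
Reactants: 11 5,7-dihydroxy-3-methoxyisobenzofuran-1(3H)-one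
Product: 12 5,7-bis(benzyloxy)-3-methoxyisobenzofuran-1(3H)-one (racemic)
Conditions: BnBr (2.3 equiv), K2CO3 (3 equiv), dry DMF, 50 °C
Reagents that add atoms: benzyl bromide BrCc1ccccc1
Why: Williamson etherification of both phenoxides, which are meta to the acylal-bearing carbon and so cannot expel it, gives benzyl ethers that later come off together with the benzyl ester in step 15.

Step 8
Reactants: 12 5,7-bis(benzyloxy)-3-methoxyisobenzofuran-1(3H)-one
Product: 13 5,7-bis(benzyloxy)-4-bromo-3-methoxyisobenzofuran-1(3H)-one (racemic)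
Conditions: NBS (1.05 equiv), MeCN, 0 °C to rt, dark
Reagents that add atoms: N-bromosuccinimide O=C1CCC(=O)N1Br
Why: Electrophilic aromatic bromination goes to C-4, para to the 7-benzyloxy and ortho to the 5-benzyloxy group, rather than to C-6, which is wedged between two benzyloxy groups, as is usual for resorcinol diethers.

Step 9
Reactants: 13 5,7-bis(benzyloxy)-4-bromo-3-methoxyisobenzofuran-1(3H)-one
Product: 15 5,7-bis(benzyloxy)-4-hydroxy-3-methoxyisobenzofuran-1(3H)-one (racemic), via pinacol boronate 14 (not isolated)
Conditions: B2pin2 (1.5 equiv), Pd(OAc)2 (3 mol%), SPhos (6 mol%), KOAc (3 equiv), 1,4-dioxane, 90 °C; filter; then 30% H2O2, THF/pH 7 phosphate buffer, 0 °C to rt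
Reagents that add atoms: hydrogen peroxide OO
Why: Miyaura borylation with a bulky biaryl phosphine tolerates the two ortho substituents and the weak base KOAc spares the acylal, and the boronate is then oxidised by 1,2-aryl migration to oxygen at pH 7, where phenol 15 stays protonated and cannot open its acylal.

Step 10
Reactants: 16 3,5-difluorotoluene
Product: 18 2,6-difluoro-4-methylbenzaldehyde, via aryllithium 17 (not isolated)
Conditions: n-BuLi (1.05 equiv), THF, −78 °C, 1 h; DMF (1.5 equiv), −78 to 0 °C; aq. HCl
Reagents that add atoms: N,N-dimethylformamide CN(C)C=O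
Why: Directed ortho-metalation removes the most acidic proton, the one between the two fluorines, and the aryllithium is formylated by DMF (Bouveault-type formylation).

Step 11
Reactants: 18 2,6-difluoro-4-methylbenzaldehyde
Product: 19 2-fluoro-6-methoxy-4-methylbenzaldehyde
Conditions: NaOMe (1.05 equiv), MeOH, 0 to 55 °C
Reagents that add atoms: sodium methoxide [Na+].[O-]C
Why: SNAr ortho to the aldehyde replaces one of two equivalent fluorides, so no regiochemical issue arises, and the new methoxy group slows a second substitution.

Step 12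
Reactants: 19 2-fluoro-6-methoxy-4-methylbenzaldehyde
Product: 20 3-bromo-2-fluoro-6-methoxy-4-methylbenzaldehyde
Conditions: NBS (1.05 equiv), DMF, rt
Reagents that add atoms: N-bromosuccinimide O=C1CCC(=O)N1Br
Why: Electrophilic aromatic bromination is steered by the strongest donor to the position para to OMe (also ortho to CH3 and beside the small F), the pattern known from o-anisaldehydes and 3-fluoroanisoles.

Step 13
Reactants: 20 3-bromo-2-fluoro-6-methoxy-4-methylbenzaldehyde
Product: 21 benzyl 2-fluoro-3-formyl-4-methoxy-6-methylbenzoate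
Conditions: CO (3 bar), BnOH (3 equiv), Pd(OAc)2 (3 mol%), Xantphos (4 mol%), Et3N (2 equiv), toluene, 85 °C
Reagents that add atoms: carbon monoxide [C-]#[O+]; benzyl alcohol OCc1ccccc1
Why: Palladium-catalysed alkoxycarbonylation (oxidative addition of zerovalent palladium to C–Br, CO insertion, benzyl alcoholysis) installs the carboxyl carbon without organometallic reagents that would attack the aldehyde, and Et3N is too weak a base to make benzyl oxide displace fluoride.

Step 14
Reactants: 15 5,7-bis(benzyloxy)-4-hydroxy-3-methoxyisobenzofuran-1(3H)-one; 21 benzyl 2-fluoro-3-formyl-4-methoxy-6-methylbenzoate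
Product: 22 benzyl 2-{[5,7-bis(benzyloxy)-3-methoxy-1-oxo-1,3-dihydroisobenzofuran-4-yl]oxy}-3-formyl-4-methoxy-6-methylbenzoate (racemic)
Conditions: Cs2CO3 (1.3 equiv), dry DMF, 4 Å MS, 70 °C
Reagents that add atoms: none
Why: In this SNAr the fluoride of 21 lies ortho to both the formyl and the ester group and the only free hydroxyl of 15 is the one at C-4, so the ether oxygen is placed unambiguously, and every side equilibrium of the phenoxide is reversible while fluoride loss is not.

Step 15
Reactants: 22 tribenzyl diaryl ether
Product: 23 2-[(5,7-dihydroxy-3-methoxy-1-oxo-1,3-dihydroisobenzofuran-4-yl)oxy]-3-formyl-4-methoxy-6-methylbenzoic acid (racemic)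
Conditions: H2 (1 atm), 10% Pd/C, EtOAc, rt, stopped at 3 equiv H2
Reagents that add atoms: none
Why: Hydrogenolysis cleaves the two aryl benzyl ethers and the benzyl ester much faster than it touches the hindered, electron-rich 2,6-dioxygenated benzaldehyde or the methyl acylal.

Step 16
Reactants: 23 dihydroxy acid
Product: 25 4-hydroxy-1,10-dimethoxy-8-methyl-3,7-dioxo-1,3-dihydro-7H-isobenzofuro[4,5-b][1,4]benzodioxepine-11-carbaldehyde (racemic methyl pseudo-ester of the target), via O-acylisourea 24 (not isolated)
Conditions: DCC (1.3 equiv), DMAP (0.1 equiv), CH2Cl2, 2 mM, 0 °C to rt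
Reagents that add atoms: none
Why: Steglich-type carbodiimide lactonisation under high dilution acylates the 5-OH of the phthalide, the only hydroxyl that can reach the activated carboxyl (seven-membered ring), whereas the 7-OH is remote and hydrogen-bonded to the lactone carbonyl.

Step 17
Reactants: 25 racemic methyl pseudo-ester; 26 (R)-1-phenylethanol
Product: 28 (1S)-4-hydroxy-10-methoxy-8-methyl-3,7-dioxo-1-[(1R)-1-phenylethoxy]-1,3-dihydro-7H-isobenzofuro[4,5-b][1,4]benzodioxepine-11-carbaldehyde, via C-1 epimer mixture 27 (not isolated)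
Conditions: 26 (3 equiv), PPTS (0.1 equiv), toluene, 5 Å MS, 55 °C, 24 h; then SiO2 chromatography and crystallisation; (1R) epimer resubmitted
Reagents that add atoms: none
Why: Mild acid-catalysed transacetalisation through the benzylic oxocarbenium ion swaps OMe for the (R)-1-phenylethoxy group and gives both C-1 epimers, which are diastereomers and are separated (classical resolution through a chiral auxiliary, configuration read from a crystal structure against the known (R) centre), while the unwanted epimer is re-equilibrated under the same conditions, so C-1 is set as S here.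

Step 18
Reactants: 28 (1S,1'R) pseudo-ester
Product: 29 (1S)-1,4-dihydroxy-10-methoxy-8-methyl-3,7-dioxo-1,3-dihydro-7H-isobenzofuro[4,5-b][1,4]benzodioxepine-11-carbaldehyde (CNP0216483.1)
Conditions: H2 (1 atm), 20% Pd(OH)2/C, dry EtOAc, 0–5 °C, stopped at 1 equiv H2; cold filtration, evaporation below 15 °C, crystallisation from cold EtOAc/heptane
Reagents that add atoms: none
Why: Neutral hydrogenolysis breaks the O–CH(CH3)Ph bond of the auxiliary and no bond to C-1, so the (S) configuration passes into the lactol with retention, and the aprotic, acid- and base-free medium at low temperature keeps ring–chain tautomerism from scrambling it.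

## Compound list
1 | methyl acetoacetate | CC(=O)CC(=O)OC | starting material
2 | methyl (E)-but-2-enoate | C/C=C/C(=O)OC | starting material
3 | dimethyl 2-acetyl-3-methylpentanedioate (Michael adduct, stereoisomer mixture) | COC(=O)CC(C)C(C(C)=O)C(=O)OC | intermediate
4 | methyl 2-hydroxy-6-methyl-4-oxocyclohex-2-ene-1-carboxylate (racemic) | COC(=O)C1C(C)CC(=O)C=C1O | intermediate
5 | methyl 3-bromo-2-hydroxy-6-methyl-4-oxocyclohex-2-ene-1-carboxylate | COC(=O)C1C(C)CC(=O)C(Br)=C1O | intermediate
6 | methyl 2,4-dihydroxy-6-methylbenzoate | COC(=O)c1c(C)cc(O)cc1O | intermediate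
7 | methyl 2,4-diacetoxy-6-methylbenzoate | COC(=O)c1c(C)cc(OC(C)=O)cc1OC(C)=O | intermediate
8 | methyl 2,4-diacetoxy-6-(bromomethyl)benzoate | COC(=O)c1c(CBr)cc(OC(C)=O)cc1OC(C)=O | intermediate
9 | methyl 2,4-diacetoxy-6-(dibromomethyl)benzoate | COC(=O)c1c(C(Br)Br)cc(OC(C)=O)cc1OC(C)=O | intermediate
10 | 3,5,7-trihydroxyisobenzofuran-1(3H)-one (racemic) | OC1OC(=O)c2c(O)cc(O)cc12 | intermediate
11 | 5,7-dihydroxy-3-methoxyisobenzofuran-1(3H)-one (racemic) | COC1OC(=O)c2c(O)cc(O)cc12 | intermediate
12 | 5,7-bis(benzyloxy)-3-methoxyisobenzofuran-1(3H)-one (racemic) | COC1OC(=O)c2c(OCc3ccccc3)cc(OCc3ccccc3)cc12 | intermediate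
13 | 5,7-bis(benzyloxy)-4-bromo-3-methoxyisobenzofuran-1(3H)-one (racemic) | COC1OC(=O)c2c(OCc3ccccc3)cc(OCc3ccccc3)c(Br)c12 | intermediate
14 | 5,7-bis(benzyloxy)-3-methoxy-4-(4,4,5,5-tetramethyl-1,3,2-dioxaborolan-2-yl)isobenzofuran-1(3H)-one (racemic) | COC1OC(=O)c2c(OCc3ccccc3)cc(OCc3ccccc3)c(B3OC(C)(C)C(C)(C)O3)c12 | intermediate
15 | 5,7-bis(benzyloxy)-4-hydroxy-3-methoxyisobenzofuran-1(3H)-one (racemic) | COC1OC(=O)c2c(OCc3ccccc3)cc(OCc3ccccc3)c(O)c12 | intermediate
16 | 3,5-difluorotoluene | Cc1cc(F)cc(F)c1 | starting material
17 | (2,6-difluoro-4-methylphenyl)lithium | [Li]c1c(F)cc(C)cc1F | intermediate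
18 | 2,6-difluoro-4-methylbenzaldehyde | Cc1cc(F)c(C=O)c(F)c1 | intermediate
19 | 2-fluoro-6-methoxy-4-methylbenzaldehyde | COc1cc(C)cc(F)c1C=O | intermediate
20 | 3-bromo-2-fluoro-6-methoxy-4-methylbenzaldehyde | COc1cc(C)c(Br)c(F)c1C=O | intermediate
21 | benzyl 2-fluoro-3-formyl-4-methoxy-6-methylbenzoate | COc1cc(C)c(C(=O)OCc2ccccc2)c(F)c1C=O | intermediate
22 | benzyl 2-{[5,7-bis(benzyloxy)-3-methoxy-1-oxo-1,3-dihydroisobenzofuran-4-yl]oxy}-3-formyl-4-methoxy-6-methylbenzoate (racemic) | COc1cc(C)c(C(=O)OCc2ccccc2)c(Oc2c(OCc3ccccc3)cc(OCc3ccccc3)c3c2C(OC)OC3=O)c1C=O | intermediate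
23 | 2-[(5,7-dihydroxy-3-methoxy-1-oxo-1,3-dihydroisobenzofuran-4-yl)oxy]-3-formyl-4-methoxy-6-methylbenzoic acid (racemic) | COc1cc(C)c(C(=O)O)c(Oc2c(O)cc(O)c3c2C(OC)OC3=O)c1C=O | intermediate
24 | O-acylisourea of 23 and DCC | COc1cc(C)c(C(=O)OC(NC2CCCCC2)=NC2CCCCC2)c(Oc2c(O)cc(O)c3c2C(OC)OC3=O)c1C=O | intermediate
25 | racemic methyl pseudo-ester of the target (1-OMe depsidone) | COc1cc(C)c2c(c1C=O)Oc1c(cc(O)c3c1C(OC)OC3=O)OC2=O | intermediate
26 | (R)-1-phenylethanol | C[C@@H](O)c1ccccc1 | starting material
27 | 1-[(1R)-1-phenylethoxy] depsidone, mixture of C-1 epimers | COc1cc(C)c2c(c1C=O)Oc1c(cc(O)c3c1C(O[C@H](C)c1ccccc1)OC3=O)OC2=O | intermediate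
28 | (1S)-1-[(1R)-1-phenylethoxy] depsidone | COc1cc(C)c2c(c1C=O)Oc1c(cc(O)c3c1[C@@H](O[C@H](C)c1ccccc1)OC3=O)OC2=O | intermediate
29 | (1S)-1,4-dihydroxy-10-methoxy-8-methyl-3,7-dioxo-1,3-dihydro-7H-isobenzofuro[4,5-b][1,4]benzodioxepine-11-carbaldehyde | COc1cc(C)c2c(c1C=O)Oc1c(cc(O)c3c1[C@@H](O)OC3=O)OC2=O | target

## Step count and risk analysis
Total step count: 18. The ring B branch is steps 1–9, the ring A branch is steps 10–13, and the union and endgame are steps 14–18.
Longest linear sequence: 14 steps (1–9, then 14–18).

Steps most likely to fail: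

**Step 9.** The bromide carries two ortho substituents, so protodebromination or loss of the acylal could stall the route. The fallback replaces the C–Br/C–B route to the phenol by a metal-free C-formylation and Baeyer–Villiger route. It sets out from 12. Vilsmeier–Haack formylation (POCl3, DMF, 70 °C) at the same C-4 position gives 5,7-bis(benzyloxy)-3-methoxy-1-oxo-1,3-dihydroisobenzofuran-4-carbaldehyde F1. Oxidation with mCPBA in CH2Cl2 is a Dakin-type Baeyer–Villiger reaction in which aryl migration is favoured by the ortho and para alkoxy groups. It gives 5,7-bis(benzyloxy)-3-methoxy-1-oxo-1,3-dihydroisobenzofuran-4-yl formate F2. Brief methanolysis (MeOH, catalytic Et3N, 0 °C) liberates the phenol, and the route is rejoined at 15.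

**Step 14.** This SNAr makes a diaryl ether with four ortho substituents. The twisted ester of 21 shields both faces of the C–F carbon, and the acylal phenoxide of 15 does not like long heating. The fallback forms the ether bond before the carboxyl carbon is in place. It sets out from 15 and the slimmer bromo-aldehyde 20, whose fluoride is activated by the ortho formyl group and inductively by the ortho bromine. SNAr (Cs2CO3, DMF, 60–70 °C) gives 2-{[5,7-bis(benzyloxy)-3-methoxy-1-oxo-1,3-dihydroisobenzofuran-4-yl]oxy}-3-bromo-6-methoxy-4-methylbenzaldehyde F3. Palladium-catalysed benzyloxycarbonylation of its C–Br bond follows (CO 5 bar, BnOH, Pd(OAc)2, di(1-adamantyl)-n-butylphosphine, Et3N, toluene, 100 °C). This brings in the ester afterwards, and the route is rejoined at 22.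

**Step 18.** The hydrogenolysis must spare the aldehyde and the C-1–O bonds, and the freed lactol may lose optical purity. The fallback gives up the auxiliary and resolves the free lactol itself. It sets out from 25. Mild hydrolysis (THF/0.5 M aq. HCl, 40 °C) gives the racemic lactol F4. Preparative enantioselective SFC at 5 °C follows, on an immobilised amylose tris(3,5-dimethylphenylcarbamate) phase with CO2/MeCN. The (S)-enantiomer is collected into cold receivers and crystallised at once. The (1R)-enantiomer F5 is racemised by warming with a trace of acid and re-injected. The route is rejoined at 29.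

## Further compounds
F1 | step 9 | 5,7-bis(benzyloxy)-3-methoxy-1-oxo-1,3-dihydroisobenzofuran-4-carbaldehyde (racemic) | COC1OC(=O)c2c(OCc3ccccc3)cc(OCc3ccccc3)c(C=O)c12
F2 | step 9 | 5,7-bis(benzyloxy)-3-methoxy-1-oxo-1,3-dihydroisobenzofuran-4-yl formate (racemic) | COC1OC(=O)c2c(OCc3ccccc3)cc(OCc3ccccc3)c(OC=O)c12
F3 | step 14 | 2-{[5,7-bis(benzyloxy)-3-methoxy-1-oxo-1,3-dihydroisobenzofuran-4-yl]oxy}-3-bromo-6-methoxy-4-methylbenzaldehyde (racemic) | COc1cc(C)c(Br)c(Oc2c(OCc3ccccc3)cc(OCc3ccccc3)c3c2C(OC)OC3=O)c1C=O
F4 | step 18 | racemic 1,4-dihydroxy-10-methoxy-8-methyl-3,7-dioxo-1,3-dihydro-7H-isobenzofuro[4,5-b][1,4]benzodioxepine-11-carbaldehyde | COc1cc(C)c2c(c1C=O)Oc1c(cc(O)c3c1C(O)OC3=O)OC2=O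
F5 | step 18 | (1R)-enantiomer of the target | COc1cc(C)c2c(c1C=O)Oc1c(cc(O)c3c1[C@H](O)OC3=O)OC2=O
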